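## Retrosynthetic overview

- Target 22 comes from chromone 21 by BBr3 cleavage of three methyl ethers. Chromone 21 comes from the o-hydroxyaryl 1,3-diketone 20 by acid cyclodehydration (O1–C2 bond), which closes the chromone pyranone, ring C, last.
- The strategy rests on ring A (C4a, C5, C6, C7, C8, C8a): a methyl on C5, the acyl carbon C4 on C4a and oxygens on C7 and C8a are what a 1,1,3-trioxygenated buta-1,3-diene delivers to a but-2-ynoyl ketone. Diketone 20 therefore comes from a [4+2] benzannulation (bonds C5–C6 and C4a–C8a) of alkynyl diketone 14 with diene 17.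
- The diene is the open-chain 1-methoxy-1,3-bis(trimethylsilyloxy)buta-1,3-diene. A diene whose C1 and C3 oxygens are tied into a dioxine ring is locked s-trans and cannot bridge the two alkyne carbons.
- Diketone 14 comes from oxidation of aldol 13, made from ring-B aldehyde 10 and the lithium enolate of pent-3-yn-2-one. In this way no base has to choose between an aryl methyl ketone and the more acidic ArCH2–pyranone methylene. Aldehyde 10 comes from formylation of 8, and 8 from acid 1 and dioxinone 2.
- Ring order: ring B is bought, the 2-pyranone is made first (step 2), ring A second (step 8), ring C last (step 9).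

Key step: step 8

Assumption: the 1,3-diketones 14 and 20 are drawn as diketo tautomers but should exist mainly as chelated enols (20 partly as its cyclic hemiketal), and aldol 13 is racemic, its stereocentre being removed in step 6.

## Route

Step 1
Reactants: 1 (3,5-dimethoxyphenyl)acetic acid; 2 2,2,6-trimethyl-4H-1,3-dioxin-4-one
Product: 5 6-[3-(3,5-dimethoxyphenyl)-2-oxopropyl]-2,2-dimethyl-4H-1,3-dioxin-4-one, via acyl imidazole 3 (not isolated), via lithium dienolate 4 (not isolated)
Conditions: 1, CDI, THF, rt; added to 2 + LiN(SiMe3)2 (2.2 equiv each), THF, −78 °C to −40 °C; then 1 M HCl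
Reagents that add atoms: none
Why: Claisen-type C-acylation, in which the vinylogous lithium enolate of the dioxinone is acylated at its exocyclic γ-carbon by the acyl imidazole, the second equivalent of enolate taking up the acidic proton of the product.

Step 2
Reactants: 5 6-[3-(3,5-dimethoxyphenyl)-2-oxopropyl]-2,2-dimethyl-4H-1,3-dioxin-4-one
Product: 7 6-[(3,5-dimethoxyphenyl)methyl]-4-hydroxy-2H-pyran-2-one, via acylketene 6 (not isolated)
Conditions: toluene, 110 °C
Reagents that add atoms: none
Why: Thermal retro-[4+2] loss of acetone from the dioxinone should give the acylketene, which is trapped by the enol oxygen of the δ-ketone to close the 4-hydroxy-2-pyranone (acylketene lactonisation).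

Step 3
Reactants: 7 6-[(3,5-dimethoxyphenyl)methyl]-4-hydroxy-2H-pyran-2-one
Product: 8 6-[(3,5-dimethoxyphenyl)methyl]-4-methoxy-2H-pyran-2-one
Conditions: Me2SO4, K2CO3, acetone, 56 °C
Reagents that add atoms: dimethyl sulfate COS(=O)(=O)OC
Why: O-alkylation of the vinylogous acid with a hard methylating agent and K2CO3 is the standard entry to 4-methoxy-2-pyranones, methylation at the 4-oxygen being expected to dominate.

Step 4
Reactants: 8 6-[(3,5-dimethoxyphenyl)methyl]-4-methoxy-2H-pyran-2-one
Product: 10 2,4-dimethoxy-6-[(4-methoxy-2-oxo-2H-pyran-6-yl)methyl]benzaldehyde, via iminium salt 9 (not isolated)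
Conditions: POCl3, DMF, 0 °C to 50 °C; then ice–water, rt
Reagents that add atoms: N,N-dimethylformamide CN(C)C=O; water O
Why: Vilsmeier–Haack formylation should take place on the dimethoxybenzene ring, by far the most nucleophilic π-system, at the position beside the CH2 (para to one methoxyl, ortho to the other) as with 3,5-dimethoxytoluene, the site between the two methoxyls being more hindered and the electron-poor pyranone unreactive.

Step 5
Reactants: 10 2,4-dimethoxy-6-[(4-methoxy-2-oxo-2H-pyran-6-yl)methyl]benzaldehyde; 11 pent-3-yn-2-one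
Product: 13 1-[2,4-dimethoxy-6-[(4-methoxy-2-oxo-2H-pyran-6-yl)methyl]phenyl]-1-hydroxyhex-4-yn-3-one (racemic), via lithium enolate 12 (not isolated)
Conditions: 11, LiN(SiMe3)2, THF, −78 °C; then 10, −78 °C; AcOH quench at −78 °C
Reagents that add atoms: none
Why: Aldol addition of the preformed lithium enolate of the methyl ynone to the aldehyde at low temperature, in which only 11 is exposed to free base and carbonyl addition should outrun proton transfer from the ArCH2–pyranone methylene; the carbinol centre forms racemic and is removed in step 6.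

Step 6
Reactants: 13 1-[2,4-dimethoxy-6-[(4-methoxy-2-oxo-2H-pyran-6-yl)methyl]phenyl]-1-hydroxyhex-4-yn-3-one
Product: 14 1-[2,4-dimethoxy-6-[(4-methoxy-2-oxo-2H-pyran-6-yl)methyl]phenyl]hex-4-yne-1,3-dione
Conditions: Dess–Martin periodinane, NaHCO3, CH2Cl2, 0 °C to rt
Reagents that add atoms: none
Why: Dess–Martin oxidation of a β-hydroxy ketone to the 1,3-diketone under buffered, non-basic conditions should spare the ynone and avoid acid- or base-induced 6-endo closure of the enol onto the alkyne.

Step 7
Reactants: 15 methyl 3-(trimethylsilyloxy)but-2-enoate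
Product: 17 1-methoxy-1,3-bis(trimethylsilyloxy)buta-1,3-diene, via lithium dienolate 16 (not isolated)
Conditions: LiN(i-Pr)2, THF, −78 °C; Me3SiCl, −78 °C to rt; non-aqueous work-up, distillation
Reagents that add atoms: chlorotrimethylsilane C[Si](C)(C)Cl
Why: γ-Deprotonation of the silyloxy crotonate and O-silylation of the ester dienolate is the standard preparation of this 1,3-bis(silyloxy) ketene-acetal diene.

Step 8
Reactants: 14 1-[2,4-dimethoxy-6-[(4-methoxy-2-oxo-2H-pyran-6-yl)methyl]phenyl]hex-4-yne-1,3-dione; 17 1-methoxy-1,3-bis(trimethylsilyloxy)buta-1,3-diene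
Product: 20 1-(2,4-dihydroxy-6-methylphenyl)-3-[2,4-dimethoxy-6-[(4-methoxy-2-oxo-2H-pyran-6-yl)methyl]phenyl]propane-1,3-dione, via silyl enol ether 18 (not isolated), via cycloadduct 19 (not isolated)
Conditions: N,O-bis(trimethylsilyl)acetamide, toluene, rt; then 17 (2.5 equiv), 90 °C; then 1 M HCl, THF, rt
Reagents that add atoms: none
Why: Silylation first turns the chelated enol of 14 into silyl enol ether 18, so that no acidic OH protodesilylates the ketene acetal and the enol oxygen is blocked from closing 6-endo onto the alkyne. Diene 17 then adds to the ynone triple bond in a thermal, asynchronous [4+2] cycloaddition, the known resorcinol synthesis from 1,1,3-trioxygenated butadienes and acetylenic ketones or esters: its unsubstituted C4 terminus, which carries the largest HOMO coefficient, bonds to the methyl-bearing β-carbon of the ynone (C5–C6) and the ketene-acetal carbon C1 bonds to the α-carbon (C4a–C8a). Ring A is thereby closed intermolecularly as cyclohexa-1,4-diene 19, and the acid work-up cleaves the silyl groups so that the C1 hemiketal expels methanol and the ring tautomerises to the resorcinol. The diene is open-chain on purpose, since it can reach the s-cis conformation that a dioxine-bridged diene cannot. No stereocentre survives the step. The selectivities needed are the regiochemistry (methyl next to the acyl-bearing carbon), fixed by the matched polarisation of diene and ynone, and [4+2] addition across the alkyne in preference to Michael/aldol annulation at the ketone carbonyl, which the absence of a Lewis acid and the vinylogous silyl ester character of that carbonyl should secure.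

Step 9
Reactants: 20 1-(2,4-dihydroxy-6-methylphenyl)-3-[2,4-dimethoxy-6-[(4-methoxy-2-oxo-2H-pyran-6-yl)methyl]phenyl]propane-1,3-dione
Product: 21 2-[2,4-dimethoxy-6-[(4-methoxy-2-oxo-2H-pyran-6-yl)methyl]phenyl]-7-hydroxy-5-methyl-4H-chromen-4-one
Conditions: H2SO4 (cat.), AcOH, 80 °C
Reagents that add atoms: none
Why: Acid-catalysed cyclodehydration of a 1-(2-hydroxyaryl)-1,3-diketone (the closing step of the Baker–Venkataraman flavone synthesis), in which the C8a hydroxyl adds to the ring-B carbonyl and water is lost; ring B carries no free hydroxyl, so only this chromone can form.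

Step 10
Reactants: 21 2-[2,4-dimethoxy-6-[(4-methoxy-2-oxo-2H-pyran-6-yl)methyl]phenyl]-7-hydroxy-5-methyl-4H-chromen-4-one
Product: 22 2-[2,4-dihydroxy-6-[(4-hydroxy-2-oxo-2H-pyran-6-yl)methyl]phenyl]-7-hydroxy-5-methyl-4H-chromen-4-one
Conditions: BBr3 (excess), CH2Cl2, −78 °C to rt; then H2O
Reagents that add atoms: none
Why: Lewis-acid ether cleavage with BBr3 should remove the two aryl methyl ethers and the vinylogous methyl ester of the pyranone, while the chromone, the pyranone lactone and the CH2 bridge are expected to survive at or below room temperature.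

## Compound list

1 | (3,5-dimethoxyphenyl)acetic acid | COc1cc(CC(=O)O)cc(OC)c1 | starting material
2 | 2,2,6-trimethyl-4H-1,3-dioxin-4-one | CC1=CC(=O)OC(C)(C)O1 | starting material
3 | 1-[(3,5-dimethoxyphenyl)acetyl]-1H-imidazole (not isolated) | COc1cc(CC(=O)n2ccnc2)cc(OC)c1 | intermediate
4 | lithium 2,2-dimethyl-6-methylidene-6H-1,3-dioxin-4-olate (not isolated) | [Li+].C=C1C=C([O-])OC(C)(C)O1 | intermediate
5 | 6-[3-(3,5-dimethoxyphenyl)-2-oxopropyl]-2,2-dimethyl-4H-1,3-dioxin-4-one | COc1cc(CC(=O)CC2=CC(=O)OC(C)(C)O2)cc(OC)c1 | intermediate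
6 | 6-(3,5-dimethoxyphenyl)-3,5-dioxohex-1-en-1-one (acylketene, not isolated) | COc1cc(CC(=O)CC(=O)C=C=O)cc(OC)c1 | intermediate
7 | 6-[(3,5-dimethoxyphenyl)methyl]-4-hydroxy-2H-pyran-2-one | COc1cc(Cc2cc(O)cc(=O)o2)cc(OC)c1 | intermediate
8 | 6-[(3,5-dimethoxyphenyl)methyl]-4-methoxy-2H-pyran-2-one | COc1cc(Cc2cc(OC)cc(=O)o2)cc(OC)c1 | intermediate
9 | [2,4-dimethoxy-6-[(4-methoxy-2-oxo-2H-pyran-6-yl)methyl]phenyl]methylidene-dimethylammonium dichlorophosphate (not isolated) | C[N+](C)=Cc1c(OC)cc(OC)cc1Cc1cc(OC)cc(=O)o1.[O-]P(=O)(Cl)Cl | intermediate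
10 | 2,4-dimethoxy-6-[(4-methoxy-2-oxo-2H-pyran-6-yl)methyl]benzaldehyde | O=Cc1c(OC)cc(OC)cc1Cc1cc(OC)cc(=O)o1 | intermediate
11 | pent-3-yn-2-one | CC#CC(C)=O | starting material
12 | lithium pent-1-en-3-yn-2-olate (not isolated) | [Li+].[O-]C(=C)C#CC | intermediate
13 | 1-[2,4-dimethoxy-6-[(4-methoxy-2-oxo-2H-pyran-6-yl)methyl]phenyl]-1-hydroxyhex-4-yn-3-one (racemic) | CC#CC(=O)CC(O)c1c(OC)cc(OC)cc1Cc1cc(OC)cc(=O)o1 | intermediate
14 | 1-[2,4-dimethoxy-6-[(4-methoxy-2-oxo-2H-pyran-6-yl)methyl]phenyl]hex-4-yne-1,3-dione | CC#CC(=O)CC(=O)c1c(OC)cc(OC)cc1Cc1cc(OC)cc(=O)o1 | intermediate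
15 | methyl 3-(trimethylsilyloxy)but-2-enoate (commercial E/Z mixture) | COC(=O)C=C(C)O[Si](C)(C)C | starting material
16 | lithium 1-methoxy-3-(trimethylsilyloxy)buta-1,3-dien-1-olate (not isolated) | [Li+].COC([O-])=CC(=C)O[Si](C)(C)C | intermediate
17 | 1-methoxy-1,3-bis(trimethylsilyloxy)buta-1,3-diene (C1=C2 geometry uncontrolled and without consequence) | COC(O[Si](C)(C)C)=CC(=C)O[Si](C)(C)C | intermediate
18 | (1Z)-1-[2,4-dimethoxy-6-[(4-methoxy-2-oxo-2H-pyran-6-yl)methyl]phenyl]-1-(trimethylsilyloxy)hex-1-en-4-yn-3-one (not isolated; drawn as one of the O-silyl isomers, which interconvert by silyl shift) | CC#CC(=O)/C=C(\O[Si](C)(C)C)c1c(OC)cc(OC)cc1Cc1cc(OC)cc(=O)o1 | intermediate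
19 | (2Z)-3-[2,4-dimethoxy-6-[(4-methoxy-2-oxo-2H-pyran-6-yl)methyl]phenyl]-1-[6-methoxy-2-methyl-4,6-bis(trimethylsilyloxy)cyclohexa-1,4-dien-1-yl]-3-(trimethylsilyloxy)prop-2-en-1-one (racemic, not isolated) | COC1(O[Si](C)(C)C)C=C(O[Si](C)(C)C)CC(C)=C1C(=O)/C=C(\O[Si](C)(C)C)c1c(OC)cc(OC)cc1Cc1cc(OC)cc(=O)o1 | intermediate
20 | 1-(2,4-dihydroxy-6-methylphenyl)-3-[2,4-dimethoxy-6-[(4-methoxy-2-oxo-2H-pyran-6-yl)methyl]phenyl]propane-1,3-dione | Cc1cc(O)cc(O)c1C(=O)CC(=O)c1c(OC)cc(OC)cc1Cc1cc(OC)cc(=O)o1 | intermediate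
21 | 2-[2,4-dimethoxy-6-[(4-methoxy-2-oxo-2H-pyran-6-yl)methyl]phenyl]-7-hydroxy-5-methyl-4H-chromen-4-one | Cc1cc(O)cc2oc(-c3c(OC)cc(OC)cc3Cc3cc(OC)cc(=O)o3)cc(=O)c12 | intermediate
22 | 2-[2,4-dihydroxy-6-[(4-hydroxy-2-oxo-2H-pyran-6-yl)methyl]phenyl]-7-hydroxy-5-methyl-4H-chromen-4-one | Cc1cc(O)cc2oc(-c3c(O)cc(O)cc3Cc3cc(O)cc(=O)o3)cc(=O)c12 | target

## Step count and risks

Total step count: 10. Longest linear sequence: 9 steps (steps 1–6, then 8–10); step 7 is the side branch to the diene.

Steps most likely to fail: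

1. Step 8. The silylated diketone is a vinylogous ester and may be a sluggish dienophile. At the temperature then needed the diene may decompose, or the enol ether oxygen may close 6-endo-dig onto the alkyne to give a 4-pyranone. The C1 ketal may also lose silanol in place of methanol, leaving the C8a oxygen methylated. The fallback sets out from 13 and comes back at 21. Aldol 13 would be silylated (TBSOTf, 2,6-lutidine, CH2Cl2, −78 °C) to the β-silyloxy ynone F1, a plain, non-enolised ynone that cannot form a pyranone. Cycloaddition with 17 (toluene, 60–80 °C) should give the cyclohexadiene cycloadduct F2 and, after dilute acid, the resorcinol β-silyloxy ketone F3. p-TsOH in toluene should then eliminate silanol to the 2'-hydroxychalcone F4, and iodine (cat.) in DMSO at 120–130 °C, the usual oxidative cyclisation of 2'-hydroxychalcones to flavones, should give chromone 21.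

2. Step 6. The hypervalent iodine reagent may over-oxidise the doubly activated central CH2 of the diketone. The acetic acid released, or silica gel, may trigger 6-endo-dig closure of the enol onto the alkyne during reaction or purification. The fallback sets out from 10 and comes back at 14. Pinnick oxidation of aldehyde 10 (NaClO2, NaH2PO4, 2-methylbut-2-ene, t-BuOH/H2O) should give the benzoic acid F5, and CDI in THF the acyl imidazole F6. Claisen acylation of lithium enolate 12 (2.2 equiv, THF, −78 °C) with F6 should then deliver 14 as its lithium chelate, released by a cold citric acid quench, so that no oxidant meets the diketone.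

3. Step 5. Proton transfer from the ArCH2–pyranone methylene of 10 to the enolate, retro-aldol cleavage on warming, or Michael self-condensation of the ynone enolate may erode the addition. The fallback sets out from 11 and comes back at 13. Ketone 11 would be converted (Me3SiOTf, Et3N, CH2Cl2, 0 °C) into the silyl enol ether F7, which should add to aldehyde 10 in a Mukaiyama aldol reaction (BF3·OEt2, CH2Cl2, −78 °C) under non-basic conditions and give 13 after aqueous work-up.

Further compounds
F1 | step 8 | 1-(tert-butyldimethylsilyloxy)-1-[2,4-dimethoxy-6-[(4-methoxy-2-oxo-2H-pyran-6-yl)methyl]phenyl]hex-4-yn-3-one (racemic) | CC#CC(=O)CC(O[Si](C)(C)C(C)(C)C)c1c(OC)cc(OC)cc1Cc1cc(OC)cc(=O)o1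
F2 | step 8 | 3-(tert-butyldimethylsilyloxy)-3-[2,4-dimethoxy-6-[(4-methoxy-2-oxo-2H-pyran-6-yl)methyl]phenyl]-1-[6-methoxy-2-methyl-4,6-bis(trimethylsilyloxy)cyclohexa-1,4-dien-1-yl]propan-1-one (racemic mixture of diastereomers) | COC1(O[Si](C)(C)C)C=C(O[Si](C)(C)C)CC(C)=C1C(=O)CC(O[Si](C)(C)C(C)(C)C)c1c(OC)cc(OC)cc1Cc1cc(OC)cc(=O)o1
F3 | step 8 | 3-(tert-butyldimethylsilyloxy)-1-(2,4-dihydroxy-6-methylphenyl)-3-[2,4-dimethoxy-6-[(4-methoxy-2-oxo-2H-pyran-6-yl)methyl]phenyl]propan-1-one (racemic) | Cc1cc(O)cc(O)c1C(=O)CC(O[Si](C)(C)C(C)(C)C)c1c(OC)cc(OC)cc1Cc1cc(OC)cc(=O)o1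
F4 | step 8 | (2E)-1-(2,4-dihydroxy-6-methylphenyl)-3-[2,4-dimethoxy-6-[(4-methoxy-2-oxo-2H-pyran-6-yl)methyl]phenyl]prop-2-en-1-one | Cc1cc(O)cc(O)c1C(=O)/C=C/c1c(OC)cc(OC)cc1Cc1cc(OC)cc(=O)o1
F5 | step 6 | 2,4-dimethoxy-6-[(4-methoxy-2-oxo-2H-pyran-6-yl)methyl]benzoic acid | OC(=O)c1c(OC)cc(OC)cc1Cc1cc(OC)cc(=O)o1
F6 | step 6 | 6-[[2-(1H-imidazole-1-carbonyl)-3,5-dimethoxyphenyl]methyl]-4-methoxy-2H-pyran-2-one | O=C(c1c(OC)cc(OC)cc1Cc1cc(OC)cc(=O)o1)n1ccnc1
F7 | step 5 | 2-(trimethylsilyloxy)pent-1-en-3-yne | C=C(O[Si](C)(C)C)C#CC
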